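## Retrosynthetic overview

1. Target 20 ⇐ ester 19: the CH2C(CH3)2OH arm is made last from a CH2CO2Me arm by double methyl addition.
2. 19 ⇐ 18 by opening the O–Cc bond of ring A (O4, C4 and C3 of quinolone A, Ca, Cb, Cc). Cb=Cc is the 3,4-alkene of the 2,2-dimethyl-2H-pyrano[3,2-c]quinolone ring B; protonation at Cb gives a Cc cation stabilised by O4 of quinolone B, and the 4-OH of quinolone A sits 1,6 to Cc (Ca = side-chain CH on C3 of quinolone A, Cb = fusion CH next to CMe2, Cc = fusion OCH on C3 of quinolone B).
3. 18 ⇐ 17 ⇐ 10 + 16: the Ca–Cb bond and the Ca centre come from a rhodium/chiral diene 1,4-addition of the Cb boronate 16 to the quinolonyl acrylate 10.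
4. 10 ⇐ iodide 8 + methyl acrylate (Heck); 16 ⇐ bromide 15 ⇐ veprisine 13 ⇐ quinolone 6 + prenal; 6 ⇐ 2,3-dimethoxyaniline + diethyl malonate.
5. Ring order: the quinolone ring (step 2, material divided between both halves), ring B (step 6), ring A (step 11).

Key step: step 11

Remark (assumption): the diene antipode in step 9 is assigned from the usual face model for rhodium/diene additions to E-enoates ((R,R) ligand, attack on the re face of Ca); both antipodes are available, and the one that gives (S)-Ca is the one meant.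

## Route

Step 1
Reactants: 1 2,3-dimethoxyaniline
Product: 3 2,3-dimethoxy-N-methylaniline, via N-(methoxymethyl)aniline 2 (not isolated)
Conditions: (CH2O)n, NaOMe, MeOH, rt; then NaBH4, reflux
Reagents that add atoms: paraformaldehyde (as formaldehyde), C=O; methanol, CO (its methoxy group is carried only by intermediate 2)
Why: Condensation with formaldehyde in methanolic NaOMe should stop at the N-(methoxymethyl)aniline, and NaBH4 then reduces the iminium ion derived from it, a reductive amination that installs a single N-methyl group.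

Step 2
Reactants: 3 2,3-dimethoxy-N-methylaniline; 4 diethyl malonate
Product: 6 4-hydroxy-7,8-dimethoxy-1-methylquinolin-2(1H)-one, via malonanilate ester 5 (not isolated)
Conditions: Ph2O, 250 °C, EtOH distilled off (3 in slight excess)
Reagents that add atoms: none
Why: Thermal aminolysis of one ester gives the malonanilate, which loses ethanol and acylates the only free ortho position (para to the 3-methoxy group) in an intramolecular Friedel–Crafts-type ring closure, the classical thermal malonate cyclocondensation to 4-hydroxy-1-alkylquinolin-2-ones.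

Step 3
Reactants: 6 4-hydroxy-7,8-dimethoxy-1-methylquinolin-2(1H)-one
Product: 7 4-hydroxy-3-iodo-7,8-dimethoxy-1-methylquinolin-2(1H)-one
Conditions: NIS, DMF, rt
Reagents that add atoms: N-iodosuccinimide, O=C1CCC(=O)N1I
Why: C3 is the enol carbon of a cyclic vinylogous acid and should be iodinated far faster than the dimethoxybenzo ring (electrophilic α-halogenation of a 1,3-dicarbonyl equivalent).

Step 4
Reactants: 7 4-hydroxy-3-iodo-7,8-dimethoxy-1-methylquinolin-2(1H)-one
Product: 8 3-iodo-7,8-dimethoxy-4-(methoxymethoxy)-1-methylquinolin-2(1H)-one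
Conditions: MOMCl, iPr2NEt, CH2Cl2, 0 °C → rt
Reagents that add atoms: chloromethyl methyl ether, COCCl
Why: With C3 blocked and N1 methylated, the hard electrophile can only alkylate O4 (O-alkylation, acetal protection of the vinylogous acid).

Step 5
Reactants: 8 3-iodo-7,8-dimethoxy-4-(methoxymethoxy)-1-methylquinolin-2(1H)-one; 9 methyl acrylate
Product: 10 methyl (2E)-3-[7,8-dimethoxy-4-(methoxymethoxy)-1-methyl-2-oxo-1,2-dihydroquinolin-3-yl]prop-2-enoate
Conditions: Pd(OAc)2 (5 mol %), n-Bu4NBr, NaHCO3, DMF, 80 °C
Reagents that add atoms: none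
Why: Mizoroki–Heck reaction in which oxidative addition into the enone-like C3–I bond, syn insertion of the acrylate and β-hydride elimination give the E-enoate, the hydrogen carbonate base avoiding nucleophilic loss of the MOM group.

Step 6
Reactants: 6 4-hydroxy-7,8-dimethoxy-1-methylquinolin-2(1H)-one; 11 3-methylbut-2-enal
Product: 13 7,8-dimethoxy-2,2,6-trimethyl-2H-pyrano[3,2-c]quinolin-5(6H)-one (veprisine), via 1-oxatriene 12 (not isolated)
Conditions: pyridine, 110 °C
Reagents that add atoms: none
Why: Knoevenagel condensation at C3 gives the 1-oxatriene, whose oxa-6π electrocyclisation through O4 closes ring B as the angular dimethylpyranoquinolone, the standard annulation of 4-hydroxyquinolones with prenal.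

Step 7
Reactants: 13 veprisine
Product: 15 3-bromo-7,8-dimethoxy-2,2,6-trimethyl-2H-pyrano[3,2-c]quinolin-5(6H)-one, via trans-3,4-dibromide 14 (not isolated)
Conditions: Br2 (1.0 equiv), CH2Cl2, −78 °C; then Et3N, −78 °C → rt
Reagents that add atoms: bromine, BrBr
Why: Bromine adds across the electron-rich Cb=Cc bond with the electrophile on the nucleophilic Cb, and the Cc bromide, which ionises readily to the oxygen-stabilised cation, is lost together with the Cb proton on adding base (addition–elimination, E1-type dehydrobromination), leaving the vinyl bromide on Cb.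

Step 8
Reactants: 15 3-bromo-7,8-dimethoxy-2,2,6-trimethyl-2H-pyrano[3,2-c]quinolin-5(6H)-one
Product: 16 7,8-dimethoxy-2,2,6-trimethyl-3-(4,4,5,5-tetramethyl-1,3,2-dioxaborolan-2-yl)-2H-pyrano[3,2-c]quinolin-5(6H)-one
Conditions: B2pin2, PdCl2(dppf) (5 mol %), KOAc, 1,4-dioxane, 90 °C
Reagents that add atoms: bis(pinacolato)diboron, CC1(C)OB(OC1(C)C)B1OC(C)(C)C(C)(C)O1
Why: Miyaura borylation, in which zerovalent palladium inserts into the alkenyl C–Br bond and acetate-assisted transmetalation with B2pin2 delivers the alkenyl pinacolboronate without moving the ring alkene.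

Step 9
Reactants: 10 quinolonyl acrylate (1.0 equiv); 16 alkenyl pinacolboronate (1.5 equiv)
Product: 17 methyl (3S)-3-[7,8-dimethoxy-4-(methoxymethoxy)-1-methyl-2-oxo-1,2-dihydroquinolin-3-yl]-3-(7,8-dimethoxy-2,2,6-trimethyl-5-oxo-5,6-dihydro-2H-pyrano[3,2-c]quinolin-3-yl)propanoate
Conditions: [RhCl(C2H4)2]2 (2.5 mol %), (R,R)-Ph-bod* [(1R,4R)-2,5-diphenylbicyclo[2.2.2]octa-2,5-diene, 5.5 mol %], KOH (0.3 equiv, aq.), 1,4-dioxane/H2O 10:1, 50 °C
Reagents that add atoms: none
Why: Hayashi–Miyaura rhodium-catalysed asymmetric 1,4-addition, in which the alkenylrhodium species formed by transmetalation inserts the E-enoate at its β-carbon and is protonated by water, the C2-symmetric diene leaving one enoate face open so that the alkenyl group should arrive on the re face of Ca and set it as S.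

Step 10
Reactants: 17 MOM-protected adduct
Product: 18 methyl (3S)-3-(4-hydroxy-7,8-dimethoxy-1-methyl-2-oxo-1,2-dihydroquinolin-3-yl)-3-(7,8-dimethoxy-2,2,6-trimethyl-5-oxo-5,6-dihydro-2H-pyrano[3,2-c]quinolin-3-yl)propanoate
Conditions: HCl (cat., 0.1 M), MeOH/THF, 0 °C → rt
Reagents that add atoms: none
Why: The MOM group on the vinylogous acid oxygen is as labile as a MOM ester and should be removed by acid-catalysed acetal exchange with methanol under conditions too mild to protonate the chromene alkene or disturb Ca.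

Step 11
Reactants: 18 hydroxyquinolone–chromene precursor
Product: 19 cis-fused bis(pyranoquinolone) methyl ester, Ca (S), Cb (S), Cc (R); Hb and Hc cis, CH2CO2Me arm cis to Hb and trans to CMe2
Conditions: CF3CO2H (20 equiv), CH2Cl2 (0.02 M), 0 → 25 °C, held until the isomer composition no longer changes; aq. NaHCO3
Reagents that add atoms: none
Why: The acid protonates Cb, the terminus of the O4–C4=C3–Cc=Cb dienol ether of quinolone B, to give a Cc cation that is a vinylogous oxocarbenium ion, and the 4-OH of quinolone A, held 1,6 to Cc through C3–Ca–Cb, captures it; the closest known reaction type is the acid-catalysed intramolecular hydroalkoxylation of 2H-chromenes and styrenes by phenolic or enolic OH. Ring A closes as a six-membered ring, formally 6-endo-trig on the Cb=Cc alkene and 6-exo with respect to the cationic Cc=C3 bond. Both new centres are set under thermodynamic control, because C–O ionisation at Cc and deprotonation–reprotonation at Cb are reversible in this medium, so that the Cb/Cc isomers interconvert through the cation and the alkene. Cc (R) and the cis fusion should follow from allylic 1,3-strain with the lactam carbonyl of quinolone B, which keeps the new Cc–O bond pseudoaxial on ring B, an arrangement that only a cis-fused bicycle can hold; Cb (S) should follow from the resident Ca (S) centre, since only this cis isomer places the CH2CO2Me arm on the convex face, anti to CMe2 and clear of the lactam carbonyl of quinolone A. The step needs protonation at Cb and not at C3 of quinolone A (which would ionise the Ca–aryl bond), and closure by O4 and not by the ester; the high basicity of the dienol ether terminus, the low temperature and the non-nucleophilic medium should secure the first, and the uphill nature of acylating a vinylogous acid OH with a methyl ester should secure the second.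

Step 12
Reactants: 19 cis-fused methyl ester
Product: 20 target CNP0160874.2, Ca (S), Cb (S), Cc (R), side chain CH2C(CH3)2OH
Conditions: CeCl3 (anhydrous), MeMgBr (4 equiv), THF, −78 → 0 °C; aq. NH4Cl
Reagents that add atoms: methylmagnesium bromide, C[Mg]Br
Why: Double Grignard addition to the methyl ester, run as the organocerium reagent to suppress enolisation, should give the tertiary alcohol while the two aromatic N-methylquinolone carbonyls (vinylogous carbamates) stay untouched at low temperature; no stereocentre is involved and the mildly acidic quench spares the Cc–O linkage.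

## Compound list

1 | 2,3-dimethoxyaniline | COc1cccc(N)c1OC | starting material
2 | N-(methoxymethyl)-2,3-dimethoxyaniline (not isolated) | COCNc1cccc(OC)c1OC | intermediate
3 | 2,3-dimethoxy-N-methylaniline | CNc1cccc(OC)c1OC | intermediate
4 | diethyl malonate | CCOC(=O)CC(=O)OCC | starting material
5 | ethyl 3-[(2,3-dimethoxyphenyl)(methyl)amino]-3-oxopropanoate (not isolated) | CCOC(=O)CC(=O)N(C)c1cccc(OC)c1OC | intermediate
6 | 4-hydroxy-7,8-dimethoxy-1-methylquinolin-2(1H)-one | COc1ccc2c(O)cc(=O)n(C)c2c1OC | intermediate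
7 | 4-hydroxy-3-iodo-7,8-dimethoxy-1-methylquinolin-2(1H)-one | COc1ccc2c(O)c(I)c(=O)n(C)c2c1OC | intermediate
8 | 3-iodo-7,8-dimethoxy-4-(methoxymethoxy)-1-methylquinolin-2(1H)-one | COCOc1c(I)c(=O)n(C)c2c(OC)c(OC)ccc12 | intermediate
9 | methyl acrylate | C=CC(=O)OC | starting material
10 | methyl (2E)-3-[7,8-dimethoxy-4-(methoxymethoxy)-1-methyl-2-oxo-1,2-dihydroquinolin-3-yl]prop-2-enoate | COCOc1c(/C=C/C(=O)OC)c(=O)n(C)c2c(OC)c(OC)ccc12 | intermediate
11 | 3-methylbut-2-enal | CC(C)=CC=O | starting material
12 | 7,8-dimethoxy-1-methyl-3-(3-methylbut-2-en-1-ylidene)quinoline-2,4(1H,3H)-dione (not isolated) | COc1ccc2c(c1OC)N(C)C(=O)C(=CC=C(C)C)C2=O | intermediate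
13 | 7,8-dimethoxy-2,2,6-trimethyl-2H-pyrano[3,2-c]quinolin-5(6H)-one (veprisine) | COc1ccc2c3OC(C)(C)C=Cc3c(=O)n(C)c2c1OC | intermediate
14 | rac-trans-3,4-dibromo-7,8-dimethoxy-2,2,6-trimethyl-3,4-dihydro-2H-pyrano[3,2-c]quinolin-5(6H)-one (not isolated; one enantiomer drawn) | COc1ccc2c3OC(C)(C)[C@H](Br)[C@@H](Br)c3c(=O)n(C)c2c1OC | intermediate
15 | 3-bromo-7,8-dimethoxy-2,2,6-trimethyl-2H-pyrano[3,2-c]quinolin-5(6H)-one | COc1ccc2c3OC(C)(C)C(Br)=Cc3c(=O)n(C)c2c1OC | intermediate
16 | 7,8-dimethoxy-2,2,6-trimethyl-3-(4,4,5,5-tetramethyl-1,3,2-dioxaborolan-2-yl)-2H-pyrano[3,2-c]quinolin-5(6H)-one | COc1ccc2c3OC(C)(C)C(B4OC(C)(C)C(C)(C)O4)=Cc3c(=O)n(C)c2c1OC | intermediate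
17 | methyl (3S)-3-[7,8-dimethoxy-4-(methoxymethoxy)-1-methyl-2-oxo-1,2-dihydroquinolin-3-yl]-3-(7,8-dimethoxy-2,2,6-trimethyl-5-oxo-5,6-dihydro-2H-pyrano[3,2-c]quinolin-3-yl)propanoate | COc1ccc2c(OCOC)c(c(=O)n(C)c2c1OC)[C@@H](CC(=O)OC)C1=Cc2c(c3ccc(OC)c(OC)c3n(C)c2=O)OC1(C)C | intermediate
18 | methyl (3S)-3-(4-hydroxy-7,8-dimethoxy-1-methyl-2-oxo-1,2-dihydroquinolin-3-yl)-3-(7,8-dimethoxy-2,2,6-trimethyl-5-oxo-5,6-dihydro-2H-pyrano[3,2-c]quinolin-3-yl)propanoate | COc1ccc2c(O)c(c(=O)n(C)c2c1OC)[C@@H](CC(=O)OC)C1=Cc2c(c3ccc(OC)c(OC)c3n(C)c2=O)OC1(C)C | intermediate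
19 | cis-fused bis(pyranoquinolone) methyl ester, Ca (S), Cb (S), Cc (R) | COc1ccc2c3c(c(=O)n(C)c2c1OC)[C@@H](CC(=O)OC)[C@H]1[C@@H](O3)c2c(c3ccc(OC)c(OC)c3n(C)c2=O)OC1(C)C | intermediate
20 | CNP0160874.2, Ca (S), Cb (S), Cc (R) | COc1ccc2c3c(c(=O)n(C)c2c1OC)[C@@H](CC(C)(C)O)[C@H]1[C@@H](O3)c2c(c3ccc(OC)c(OC)c3n(C)c2=O)OC1(C)C | target

## Step count

Total steps: 12.
Longest linear sequence: 9 steps (1, 2, 6, 7, 8, 9, 10, 11, 12; the branch 1, 2, 3, 4, 5, 9, 10, 11, 12 is equally long). Quinolone 6 is divided between steps 3 and 6.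

## Steps most likely to fail

**Step 9.** Both partners are hindered: the boronate carbon is flanked by the quaternary CMe2, and the enoate β-carbon carries a doubly ortho-substituted, electron-donating quinolonyl group. Protodeboronation may therefore outrun insertion, or face discrimination may be poor. The fallback sets out from bromide 15 and quinolone 6 and comes back to the route at 18. Heck coupling of 15 with acrolein (Pd(OAc)2, n-Bu4NCl, NaHCO3, DMF) would give (2E)-3-(7,8-dimethoxy-2,2,6-trimethyl-5-oxo-5,6-dihydro-2H-pyrano[3,2-c]quinolin-3-yl)prop-2-enal F1. Iminium-catalysed Michael addition of 6 to F1 (diphenylprolinol trimethylsilyl ether, antipode chosen for Ca (S), benzoic acid co-catalyst, CH2Cl2) would give, after ring closure of the 4-OH on the aldehyde, the 2-hydroxy-3,4-dihydropyrano[3,2-c]quinolinone lactol F2. Oxidation of F2 (PhI(OAc)2, TEMPO) would give the 3,4-dihydropyrano[3,2-c]quinoline-2,5-dione lactone F3. Methanolysis of this enol ester (K2CO3 cat., MeOH, 0 °C) would free the 4-OH and give the methyl ester 18.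

**Step 11.** The equilibration may stall at a kinetic Cb/Cc isomer, the 4-OH may be diverted into lactone formation with the ester, or acid may ionise the bond between Ca and C3 of quinolone A and erode the configuration at Ca. The fallback sets out from 18 and comes back at 19, closing the same O–Cc bond under kinetic control. Phenylselenoetherification (N-(phenylseleno)phthalimide, camphorsulfonic acid cat., CH2Cl2, −78 °C) would place the electrophile on the nucleophilic Cb and add O4 to Cc in an anti sense, giving the cis-fused Cb-phenylselanyl ether F4. Bu3SnH/AIBN in toluene at 80 °C would then replace selenium by hydrogen, the tertiary Cb radical being expected to take hydrogen on the convex face, to give 19.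

**Step 7.** The dimethoxybenzo ring may be brominated competitively, or base-induced loss of HBr may take the other regiochemical course. The fallback sets out from 13 and comes back at 15. Hydroxybromination (NBS, DMSO/H2O, 0 °C) would give rac-trans-3-bromo-4-hydroxy-7,8-dimethoxy-2,2,6-trimethyl-3,4-dihydro-2H-pyrano[3,2-c]quinolin-5(6H)-one F5. Acid-catalysed dehydration of F5 through the Cc cation (TsOH, toluene, reflux with azeotropic removal of water) would then give 15 with bromine fixed on Cb.

## Further compounds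

F1 | step 9 | (2E)-3-(7,8-dimethoxy-2,2,6-trimethyl-5-oxo-5,6-dihydro-2H-pyrano[3,2-c]quinolin-3-yl)prop-2-enal | COc1ccc2c3OC(C)(C)C(/C=C/C=O)=Cc3c(=O)n(C)c2c1OC
F2 | step 9 | (4S)-4-(7,8-dimethoxy-2,2,6-trimethyl-5-oxo-5,6-dihydro-2H-pyrano[3,2-c]quinolin-3-yl)-2-hydroxy-7,8-dimethoxy-6-methyl-3,4-dihydro-2H-pyrano[3,2-c]quinolin-5(6H)-one (lactol, anomer mixture) | COc1ccc2c3OC(O)C[C@@H](C4=Cc5c(c6ccc(OC)c(OC)c6n(C)c5=O)OC4(C)C)c3c(=O)n(C)c2c1OC
F3 | step 9 | (4S)-4-(7,8-dimethoxy-2,2,6-trimethyl-5-oxo-5,6-dihydro-2H-pyrano[3,2-c]quinolin-3-yl)-7,8-dimethoxy-6-methyl-3,4-dihydro-2H-pyrano[3,2-c]quinoline-2,5(6H)-dione (lactone) | COc1ccc2c3OC(=O)C[C@@H](C4=Cc5c(c6ccc(OC)c(OC)c6n(C)c5=O)OC4(C)C)c3c(=O)n(C)c2c1OC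
F4 | step 11 | cis-fused bis(pyranoquinolone) methyl ester carrying SePh on Cb in place of hydrogen | COc1ccc2c3c(c(=O)n(C)c2c1OC)[C@@H](CC(=O)OC)[C@@]1([Se]c4ccccc4)[C@@H](O3)c2c(c3ccc(OC)c(OC)c3n(C)c2=O)OC1(C)C
F5 | step 7 | rac-trans-3-bromo-4-hydroxy-7,8-dimethoxy-2,2,6-trimethyl-3,4-dihydro-2H-pyrano[3,2-c]quinolin-5(6H)-one (one enantiomer drawn) | COc1ccc2c3OC(C)(C)[C@H](Br)[C@@H](O)c3c(=O)n(C)c2c1OC
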